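**Retrosynthetic overview**

1. Locants (iridal type): C1 = CHO carbon, C2 = its α-carbon (methyl C25), C3–C5 = hydroxypropyl arm (C3 = CH2OH), C6–C11 = cyclohexane (C6 = CH with the arm, C7 = alkylidene carbon, C10 = C(CH3)OH, C11 = spiro carbon), C12–C14 and C26 = cyclopentane (C14 = CH with the triene, C26 = CHOH), C15=C16 = trisubstituted alkene, C28 = CH2OAc.
2. Endgame: enal from the C1 allylic alcohol; C28 acetate and the Z C15=C16 bond from a Still–Gennari-type olefination of a cis-fused α-phosphono γ-lactone (O26–C28–C15–C14) with dienal 34; the lactone from C14 alkylation and hydroxyl-directed reduction of a C26 ketone.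
3. Feature used: on the cyclohexane the C10 hydroxyl and the C6 arm are cis-1,3 across the spiro carbon C11, so O(C10) and arm carbon C4 can be tied into a 2-oxabicyclo[3.3.1]non-3-ene, which is the [4+2] adduct of an enal (O=C4–C5=C6) with a C10=C11 alkene exocyclic to the cyclopentane.
4. Key disconnection: C6–C11 and O–C10 in one Lewis-acid oxa-[4+2] (cation–olefin) closure of dienal 17, which closes the cyclohexane and sets C6, C10 and C11; 17 comes from a nickel-catalysed alkylative ynal cyclization (cyclopentane plus E-tetrasubstituted alkene), a CBS reduction (the only stereocentre carried in, later erased) and an enol tosylate/Suzuki sequence (tetrasubstituted acrylate).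
5. Ring order: cyclopentane (step 4), then the cyclohexane as last ring of the skeleton (step 12, with a temporary oxa-bridge that is opened in steps 13–14); a temporary γ-lactone exists from step 20 to step 25.

Key step: step 12

Remark: 1, 2, 15 and 31 are taken as commercial. The C26 configuration that steers the key step is opposite to that of the target and is corrected by oxidation (step 18) and directed reduction (step 20).

**Route**

Step 1
Reactants: 1 pent-4-ynoic acid; 2 2-(3-bromopropyl)-1,3-dioxolane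
Product: 3 8-(1,3-dioxolan-2-yl)oct-4-ynoic acid
Conditions: n-BuLi (2.1 equiv), THF/DMPU, −78 to 0 °C; then 2, 0 °C to rt; acidic work-up
Reagents that add atoms: none
Why: Acetylide alkylation, in which the carboxylate/acetylide dianion of 1 is alkylated at the sp carbon by the primary bromide (SN2) and joins C11 to C12.

Step 2
Reactants: 3 8-(1,3-dioxolan-2-yl)oct-4-ynoic acid
Product: 4 methyl 8-(1,3-dioxolan-2-yl)oct-4-ynoate
Conditions: MeI, K2CO3, DMF, rt
Reagents that add atoms: iodomethane, CI
Why: Carboxylate O-alkylation (SN2) masks the acid as the methyl ester that the nickel and borane steps require.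

Step 3
Reactants: 4 methyl 8-(1,3-dioxolan-2-yl)oct-4-ynoate
Product: 5 methyl 9-oxonon-4-ynoate
Conditions: 1 M HCl (cat.), acetone/H2O, rt
Reagents that add atoms: water, O
Why: Acid-catalysed acetal hydrolysis frees the aldehyde (C26) while ester and alkyne are inert.

Step 4
Reactants: 5 methyl 9-oxonon-4-ynoate
Product: 6 methyl (4E)-4-(2-hydroxycyclopentylidene)pentanoate (racemic)
Conditions: Ni(cod)2 (10 mol%), Me2Zn (2.5 equiv), THF, 0 °C; aq. NH4Cl
Reagents that add atoms: dimethylzinc, C[Zn]C
Why: Nickel-catalysed alkylative cyclization of a 5-ynal, in which oxidative cyclization of Ni(0) with aldehyde and alkyne gives an oxanickelacyclopentene and methyl transfer from zinc followed by reductive elimination places the new methyl cis to the carbinol carbon, so the cyclopentane and the E-tetrasubstituted exocyclic alkene form together.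

Step 5
Reactants: 6 methyl (4E)-4-(2-hydroxycyclopentylidene)pentanoate
Product: 7 methyl (4E)-4-(2-oxocyclopentylidene)pentanoate
Conditions: Dess–Martin periodinane, NaHCO3, CH2Cl2, 0 °C to rt
Reagents that add atoms: none
Why: Dess–Martin oxidation under buffered conditions removes the racemic carbinol centre and should leave the alkene geometry untouched.

Step 6
Reactants: 7 methyl (4E)-4-(2-oxocyclopentylidene)pentanoate
Product: 8 methyl (4E)-4-[(2S)-2-hydroxycyclopentylidene]pentanoate
Conditions: (R)-2-methyl-CBS-oxazaborolidine (10 mol%), BH3·SMe2, THF, −30 °C; MeOH quench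
Reagents that add atoms: none
Why: Corey–Bakshi–Shibata reduction, in which the alkylidene carbon acts as the large and the ring CH2 as the small ketone substituent, so the (R)-catalyst should give the (S)-alcohol, the only stereocentre carried into the key step.

Step 7
Reactants: 8 methyl (4E)-4-[(2S)-2-hydroxycyclopentylidene]pentanoate
Product: 9 methyl (4E)-4-[(2S)-2-(tert-butyldimethylsilyloxy)cyclopentylidene]pentanoate
Conditions: TBSOTf, 2,6-lutidine, CH2Cl2, −78 °C
Reagents that add atoms: tert-butyldimethylsilyl trifluoromethanesulfonate, CC(C)(C)[Si](C)(C)OS(=O)(=O)C(F)(F)F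
Why: Silyl ether formation installs the bulky allylic group that later shields one face of the alkene.

Step 8
Reactants: 9 methyl (4E)-4-[(2S)-2-(tert-butyldimethylsilyloxy)cyclopentylidene]pentanoate
Product: 10 (4E)-4-[(2S)-2-(tert-butyldimethylsilyloxy)cyclopentylidene]pentanoic acid
Conditions: LiOH, THF/MeOH/H2O, rt; acidify to pH 4
Reagents that add atoms: lithium hydroxide, [Li+].[OH-]
Why: Ester saponification, to which the silyl ether and the tetrasubstituted alkene are stable.

Step 9
Reactants: 10 (4E)-4-[(2S)-2-(tert-butyldimethylsilyloxy)cyclopentylidene]pentanoic acid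
Product: 13 methyl (6E)-2-methyl-3-oxo-6-[(2S)-2-(tert-butyldimethylsilyloxy)cyclopentylidene]heptanoate (both C2 epimers), via acyl imidazolide 11 (not isolated), via acylmalonate half-ester 12 (not isolated)
Conditions: CDI, THF, rt; then potassium methyl methylmalonate, MgCl2, Et3N, THF/MeCN, 50 °C; aq. citric acid
Reagents that add atoms: potassium methyl methylmalonate, COC(=O)C(C)C([O-])=O.[K+]
Why: Masamune–Brooks homologation, in which the acyl imidazolide C-acylates the magnesium enolate of the malonate half-ester and decarboxylation gives the α-methyl β-keto ester (C7 ketone, C2, C25, C1).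

Step 10
Reactants: 13 methyl (6E)-2-methyl-3-oxo-6-[(2S)-2-(tert-butyldimethylsilyloxy)cyclopentylidene]heptanoate
Product: 14 methyl (2E,6E)-2-methyl-3-(p-tolylsulfonyloxy)-6-[(2S)-2-(tert-butyldimethylsilyloxy)cyclopentylidene]hept-2-enoate
Conditions: TsCl, N-methylimidazole, Et3N, CH2Cl2, −10 °C
Reagents that add atoms: p-toluenesulfonyl chloride, Cc1ccc(S(=O)(=O)Cl)cc1
Why: Stereoselective enol sulfonylation of a β-keto ester, in which non-chelating amine conditions favour the enolate with its oxygen anti to the ester carbonyl and should give the tetrasubstituted enol tosylate with TsO trans to CO2Me.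

Step 11
Reactants: 14 enol tosylate; 15 (E)-2-(3,3-diethoxyprop-1-en-1-yl)-4,4,5,5-tetramethyl-1,3,2-dioxaborolane
Product: 17 methyl (2E,4E)-2-methyl-6-oxo-3-{(3E)-3-[(2S)-2-(tert-butyldimethylsilyloxy)cyclopentylidene]butyl}hexa-2,4-dienoate, via diethyl acetal 16 (not isolated)
Conditions: Pd(OAc)2 (5 mol%), SPhos, K3PO4, THF/H2O, 50 °C; then PPTS, acetone/H2O, rt
Reagents that add atoms: water, O
Why: Suzuki–Miyaura coupling of the activated alkenyl tosylate proceeds with retention at both partners, fixing the acrylate geometry (C6 cis to the C2 methyl), and mild acetal hydrolysis then frees the E-enal.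

Step 12
Reactants: 17 dienal
Product: 18 methyl (2E)-2-[2'-(tert-butyldimethylsilyloxy)-1-methylspiro[2-oxabicyclo[3.3.1]non-3-ene-9,1'-cyclopentan]-6-ylidene]propanoate (C6, C10, C11 as in the target; silyloxy group trans to C6 on the cyclopentane)
Conditions: Me2AlCl (1.5 equiv), CH2Cl2, −78 to −30 °C; aq. NaHCO3/Rochelle salt
Reagents that add atoms: none
Why: Proposed new method: Me2AlCl binds the aldehyde of 17 and the s-cis enal then acts as a 1-oxadiene toward the electron-rich tetrasubstituted exocyclic alkene in a strongly asynchronous inverse-demand oxa-[4+2], with C–C bond formation from the enal β-carbon (C6) to the ring alkene carbon (C11) running ahead of capture of the developing tertiary cationic centre (C10) by the aluminium enolate oxygen. The closest known reactions are Lewis-acid-promoted hetero-Diels–Alder and ene-type cation–olefin reactions of α,β-unsaturated carbonyl compounds with unactivated alkenes and 6-endo polyene cyclizations, here used for the first time in this bridged orientation; the same C6–C11 bond with positive charge arriving at C10 is presumed to close this ring in the biosynthesis of the iridals. The cyclohexane closes 6-endo with respect to the nucleophilic alkene (three-atom tether C7–C8–C9 from C6 to C10, new bond to the distal carbon C11) and the temporary dihydropyran closes by O–C10 bond formation, so the product is a 2-oxabicyclo[3.3.1]non-3-ene with C11 as the one-carbon bridge. C11 is set by attack anti to the silyloxy group, which A(1,3) strain with the cis methyl group holds perpendicular to the alkene plane; C10 is set relative to C11 by suprafacial addition to the geometrically defined alkene (methyl cis to the silyloxy-bearing carbon); C6 is set by the bicycle, which can only form with the C5–C4 unit and the new C–O bond cis-1,3 on the cyclohexane. The step needs bond formation at C11 and not at C10 (which would give a cyclopentane); with both alkene carbons fully substituted the usual 6-endo preference of 1,5-diene cation–olefin closures should decide, helped by the inductively withdrawing allylic silyloxy group that disfavours positive charge at C11. It also needs the tetrasubstituted acrylate to keep its geometry, which the ester secures by keeping positive charge away from C2.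

Step 13
Reactants: 18 bridged enol ether
Product: 20 methyl (2E)-2-[2',3-dihydroxy-1-methylspiro[2-oxabicyclo[3.3.1]nonane-9,1'-cyclopentan]-6-ylidene]propanoate (lactol, both anomers), via desilylated enol ether 19 (not isolated)
Conditions: TBAF, THF, rt; then 1 M HCl, THF/H2O, 0 °C
Reagents that add atoms: water, O
Why: Fluoride removes the silyl ether and acid-catalysed hydration of the cyclic enol ether (protonation at C5, water at C4) gives the lactol without touching the new stereocentres.

Step 14
Reactants: 20 lactol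
Product: 21 methyl (2E)-2-[1,6-dihydroxy-6-methyl-10-(prop-2-en-1-yl)spiro[4.5]decan-9-ylidene]propanoate
Conditions: Ph3PCH3Br, KOtBu (4 equiv ylide), THF, 0 °C to rt
Reagents that add atoms: methyltriphenylphosphonium bromide, C[P+](c1ccccc1)(c1ccccc1)c1ccccc1.[Br-]
Why: Wittig methylenation of the open hydroxy-aldehyde form of the lactol adds C3 and releases the tertiary C10 hydroxyl.

Step 15
Reactants: 21 diol alkene
Product: 23 methyl (2E)-2-[1,6-dihydroxy-10-(3-hydroxypropyl)-6-methylspiro[4.5]decan-9-ylidene]propanoate, via alkylborane 22 (not isolated)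
Conditions: 9-BBN (3 equiv), THF, 0 °C to rt; then 30% H2O2, pH 7 buffer, 0 °C
Reagents that add atoms: hydrogen peroxide, OO
Why: Anti-Markovnikov hydroboration–oxidation, in which 9-BBN adds only to the monosubstituted alkene (the tetrasubstituted enoate is inert) and oxidation gives the primary C3 alcohol.

Step 16
Reactants: 23 triol ester
Product: 24 9-[(2E)-1-hydroxypropan-2-ylidene]-10-(3-hydroxypropyl)-6-methylspiro[4.5]decane-1,6-diol
Conditions: DIBAL-H (6 equiv), CH2Cl2, −78 to −20 °C; Rochelle salt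
Reagents that add atoms: none
Why: DIBAL reduces the conjugated methyl ester to the C1 allylic alcohol by 1,2-reduction without changing the alkene geometry.

Step 17
Reactants: 24 tetraol
Product: 25 bis(tert-butyldiphenylsilyl) ether of 24 at the C1 and C3 oxygens
Conditions: TBDPSCl (2.2 equiv), imidazole, DMF, 0 °C
Reagents that add atoms: tert-butyl(chloro)diphenylsilane, CC(C)(C)[Si](Cl)(c1ccccc1)c1ccccc1
Why: Selective silylation, since the bulky silyl chloride should react only with the two primary hydroxyls and leave the hindered secondary and the tertiary hydroxyl free.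

Step 18
Reactants: 25 bis-silyl ether diol
Product: 26 6-hydroxy-6-methylspiro[4.5]decan-1-one carrying the two silyl ether arms (β-hydroxy ketone)
Conditions: Dess–Martin periodinane, NaHCO3, CH2Cl2, rt
Reagents that add atoms: none
Why: Dess–Martin oxidation of the only oxidizable (secondary) hydroxyl erases the auxiliary C26 stereocentre and gives the β-hydroxy ketone needed for enolate chemistry and directed reduction.

Step 19
Reactants: 26 β-hydroxy ketone
Product: 27 methyl 2-(1-oxospiro[4.5]decan-2-yl)acetate derivative (acetate arm at C14 cis to C6)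
Conditions: LDA (2.3 equiv), THF, −78 °C; BrCH2CO2Me, DMPU, −78 to −40 °C
Reagents that add atoms: methyl bromoacetate, COC(=O)CBr
Why: Enolate alkylation of the alkoxide–enolate dianion (C14 is the only enolizable position and the enolized ketone cannot undergo retro-aldol cleavage), in which the electrophile should approach the cyclopentanone face flanked by C6–H and not the face flanked by the C10 methyl and alkoxide, placing the arm cis to C6.

Step 20
Reactants: 27 keto ester
Product: 29 cis-fused γ-lactone (O26–C28(=O)–C15–C14), via hydroxy ester 28 (not isolated)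
Conditions: Me4NBH(OAc)3, MeCN/AcOH, −20 °C; then PPTS (cat.), PhMe, 40 °C
Reagents that add atoms: none
Why: Evans–Saksena reduction, in which hydride is delivered intramolecularly from boron bound to the C10 hydroxyl to the ketone face on the side of C10 (also anti to the C14 arm), so the C26 hydroxyl ends cis to that arm and cis to C6 and then lactonizes.

Step 21
Reactants: 29 γ-lactone
Product: 30 α-[bis(2,2,2-trifluoroethoxy)phosphoryl] γ-lactone (C15 epimers)
Conditions: LDA (3.3 equiv), THF, −78 °C; ClP(O)(OCH2CF3)2, −78 to 0 °C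
Reagents that add atoms: bis(2,2,2-trifluoroethyl) phosphorochloridate, O=P(Cl)(OCC(F)(F)F)OCC(F)(F)F
Why: C-phosphorylation of the lactone enolate (excess base drives O-to-C phosphoryl transfer and deprotonates the product) gives the electron-poor phosphonate needed for a Z-selective olefination.

Step 22
Reactants: 31 6-methylhept-5-en-2-one
Product: 32 6-methylhepta-1,5-dien-2-yl trifluoromethanesulfonate
Conditions: LDA, THF, −78 °C; PhNTf2, −78 to 0 °C
Reagents that add atoms: N-phenylbis(trifluoromethanesulfonimide), O=S(=O)(N(c1ccccc1)S(=O)(=O)C(F)(F)F)C(F)(F)F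
Why: Kinetic deprotonation at the methyl group and O-triflation of the less substituted enolate give the 2-triflyloxy-1-alkene.

Step 23
Reactants: 32 vinyl triflate; 15 (E)-2-(3,3-diethoxyprop-1-en-1-yl)-4,4,5,5-tetramethyl-1,3,2-dioxaborolane
Product: 34 (2E)-8-methyl-4-methylidenenona-2,7-dienal, via diethyl acetal 33 (not isolated)
Conditions: Pd(PPh3)4 (5 mol%), K3PO4, dioxane/H2O, 60 °C; then PPTS, acetone/H2O, rt
Reagents that add atoms: water, O
Why: Suzuki–Miyaura coupling with retention of the E-alkenylboronate geometry followed by acetal hydrolysis gives the E-dienal.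

Step 24
Reactants: 30 phosphono lactone; 34 dienal
Product: 35 (Z)-α-alkylidene γ-lactone (dienyl group cis to the lactone carbonyl, trans to C14)
Conditions: KHMDS (2.1 equiv), 18-crown-6, THF, −78 °C; then 34
Reagents that add atoms: none
Why: Still–Gennari-type Horner–Wadsworth–Emmons olefination, in which the trifluoroethyl phosphonate and a dissociated potassium counter-ion make oxaphosphetane collapse kinetically controlled and should place the dienyl group cis to the carbonyl (Z).

Step 25
Reactants: 35 alkylidene lactone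
Product: 36 triol with the C28 allylic hydroxyl, the C26 hydroxyl and the C10 hydroxyl free (C1 and C3 as silyl ethers)
Conditions: DIBAL-H (5 equiv), CH2Cl2, −78 to 0 °C; Rochelle salt
Reagents that add atoms: none
Why: DIBAL reduces the α-alkylidene lactone through the lactol to the primary allylic alcohol and frees the C26 hydroxyl without touching the triene.

Step 26
Reactants: 36 triol
Product: 37 C28 acetate
Conditions: Ac2O (1.1 equiv), 2,4,6-collidine, CH2Cl2, −20 °C
Reagents that add atoms: acetic anhydride, CC(=O)OC(C)=O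
Why: Selective acylation of the unhindered primary allylic hydroxyl over the neopentyl-type secondary and the tertiary hydroxyl.

Step 27
Reactants: 37 acetate bis-silyl ether
Product: 38 acetate with free C1 and C3 hydroxyls
Conditions: TBAF/AcOH (1:1), THF, 0 °C to rt
Reagents that add atoms: none
Why: Buffered fluoride cleaves both primary silyl ethers while the acetate and the polyene are left intact.

Step 28
Reactants: 38 allylic alcohol
Product: 39 target CNP0204268.1
Conditions: MnO2 (excess), CH2Cl2, rt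
Reagents that add atoms: none
Why: Manganese dioxide oxidizes only the allylic primary alcohol (saturated primary, secondary and tertiary hydroxyls are inert) and should give the E-enal without isomerization.

**Compound list**

1 | pent-4-ynoic acid | C#CCCC(=O)O | starting material
2 | 2-(3-bromopropyl)-1,3-dioxolane | BrCCCC1OCCO1 | starting material
3 | 8-(1,3-dioxolan-2-yl)oct-4-ynoic acid | OC(=O)CCC#CCCCC1OCCO1 | intermediate
4 | methyl 8-(1,3-dioxolan-2-yl)oct-4-ynoate | COC(=O)CCC#CCCCC1OCCO1 | intermediate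
5 | methyl 9-oxonon-4-ynoate | COC(=O)CCC#CCCCC=O | intermediate
6 | methyl (4E)-4-(2-hydroxycyclopentylidene)pentanoate, racemic, alkene methyl cis to the carbinol carbon | COC(=O)CC/C(C)=C1\CCCC1O | intermediate
7 | methyl (4E)-4-(2-oxocyclopentylidene)pentanoate | COC(=O)CC/C(C)=C1\CCCC1=O | intermediate
8 | methyl (4E)-4-[(2S)-2-hydroxycyclopentylidene]pentanoate | COC(=O)CC/C(C)=C1\CCC[C@@H]1O | intermediate
9 | methyl (4E)-4-[(2S)-2-(tert-butyldimethylsilyloxy)cyclopentylidene]pentanoate | COC(=O)CC/C(C)=C1\CCC[C@@H]1O[Si](C)(C)C(C)(C)C | intermediate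
10 | (4E)-4-[(2S)-2-(tert-butyldimethylsilyloxy)cyclopentylidene]pentanoic acid | OC(=O)CC/C(C)=C1\CCC[C@@H]1O[Si](C)(C)C(C)(C)C | intermediate
11 | acyl imidazolide of 10 | O=C(CC/C(C)=C1\CCC[C@@H]1O[Si](C)(C)C(C)(C)C)n1ccnc1 | intermediate
12 | 2-acyl-2-methylmalonic acid monomethyl ester (acyl group of 10) | COC(=O)C(C)(C(=O)O)C(=O)CC/C(C)=C1\CCC[C@@H]1O[Si](C)(C)C(C)(C)C | intermediate
13 | methyl (6E)-2-methyl-3-oxo-6-[(2S)-2-(tert-butyldimethylsilyloxy)cyclopentylidene]heptanoate, both C2 epimers | COC(=O)C(C)C(=O)CC/C(C)=C1\CCC[C@@H]1O[Si](C)(C)C(C)(C)C | intermediate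
14 | methyl (2E,6E)-2-methyl-3-(p-tolylsulfonyloxy)-6-[(2S)-2-(tert-butyldimethylsilyloxy)cyclopentylidene]hept-2-enoate (TsO trans to CO2Me) | COC(=O)/C(C)=C(/OS(=O)(=O)c1ccc(C)cc1)CC/C(C)=C1\CCC[C@@H]1O[Si](C)(C)C(C)(C)C | intermediate
15 | (E)-2-(3,3-diethoxyprop-1-en-1-yl)-4,4,5,5-tetramethyl-1,3,2-dioxaborolane | CCOC(OCC)/C=C/B1OC(C)(C)C(C)(C)O1 | starting material
16 | methyl (2E,4E)-6,6-diethoxy-2-methyl-3-{(3E)-3-[(2S)-2-(tert-butyldimethylsilyloxy)cyclopentylidene]butyl}hexa-2,4-dienoate | COC(=O)/C(C)=C(/C=C/C(OCC)OCC)CC/C(C)=C1\CCC[C@@H]1O[Si](C)(C)C(C)(C)C | intermediate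
17 | methyl (2E,4E)-2-methyl-6-oxo-3-{(3E)-3-[(2S)-2-(tert-butyldimethylsilyloxy)cyclopentylidene]butyl}hexa-2,4-dienoate | COC(=O)/C(C)=C(/C=C/C=O)CC/C(C)=C1\CCC[C@@H]1O[Si](C)(C)C(C)(C)C | intermediate
18 | methyl (2E)-2-[2'-(tert-butyldimethylsilyloxy)-1-methylspiro[2-oxabicyclo[3.3.1]non-3-ene-9,1'-cyclopentan]-6-ylidene]propanoate; C6, C10, C11 as in the target, silyloxy group trans to C6 | CC(C)(C)[Si](C)(C)O[C@H]1CCC[C@]12[C@@H]3C=CO[C@@]2(C)CC/C3=C(/C)C(=O)OC | intermediate
19 | desilylated enol ether (free C26 hydroxyl of 18) | O[C@H]1CCC[C@]12[C@@H]3C=CO[C@@]2(C)CC/C3=C(/C)C(=O)OC | intermediate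
20 | lactol: methyl (2E)-2-[2',3-dihydroxy-1-methylspiro[2-oxabicyclo[3.3.1]nonane-9,1'-cyclopentan]-6-ylidene]propanoate, both anomers | O[C@H]1CCC[C@]12[C@@H]3CC(O)O[C@@]2(C)CC/C3=C(/C)C(=O)OC | intermediate
21 | methyl (2E)-2-[1,6-dihydroxy-6-methyl-10-(prop-2-en-1-yl)spiro[4.5]decan-9-ylidene]propanoate; allyl cis-1,3 to the tertiary hydroxyl | O[C@H]1CCC[C@]12[C@H](CC=C)/C(=C(\C)C(=O)OC)CC[C@]2(C)O | intermediate
22 | B-alkyl-9-borabicyclo[3.3.1]nonane adduct of 21 | O[C@H]1CCC[C@]12[C@H](CCCB3C4CCCC3CCC4)/C(=C(\C)C(=O)OC)CC[C@]2(C)O | intermediate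
23 | methyl (2E)-2-[1,6-dihydroxy-10-(3-hydroxypropyl)-6-methylspiro[4.5]decan-9-ylidene]propanoate | O[C@H]1CCC[C@]12[C@H](CCCO)/C(=C(\C)C(=O)OC)CC[C@]2(C)O | intermediate
24 | 9-[(2E)-1-hydroxypropan-2-ylidene]-10-(3-hydroxypropyl)-6-methylspiro[4.5]decane-1,6-diol | O[C@H]1CCC[C@]12[C@H](CCCO)/C(=C(\C)CO)CC[C@]2(C)O | intermediate
25 | bis(tert-butyldiphenylsilyl) ether of 24 at the C1 and C3 oxygens | O[C@H]1CCC[C@]12[C@H](CCCO[Si](c3ccccc3)(c3ccccc3)C(C)(C)C)/C(=C(\C)CO[Si](c3ccccc3)(c3ccccc3)C(C)(C)C)CC[C@]2(C)O | intermediate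
26 | β-hydroxy ketone (C26 ketone, C10 hydroxyl free) | O=C1CCC[C@]12[C@H](CCCO[Si](c3ccccc3)(c3ccccc3)C(C)(C)C)/C(=C(\C)CO[Si](c3ccccc3)(c3ccccc3)C(C)(C)C)CC[C@]2(C)O | intermediate
27 | C14-alkylated keto ester (CH2CO2Me arm cis to C6) | O=C1[C@H](CC(=O)OC)CC[C@]12[C@H](CCCO[Si](c3ccccc3)(c3ccccc3)C(C)(C)C)/C(=C(\C)CO[Si](c3ccccc3)(c3ccccc3)C(C)(C)C)CC[C@]2(C)O | intermediate
28 | hydroxy ester (C26 hydroxyl cis to the C14 arm) | O[C@@H]1[C@H](CC(=O)OC)CC[C@]12[C@H](CCCO[Si](c3ccccc3)(c3ccccc3)C(C)(C)C)/C(=C(\C)CO[Si](c3ccccc3)(c3ccccc3)C(C)(C)C)CC[C@]2(C)O | intermediate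
29 | cis-fused γ-lactone (O26–C28(=O)–C15–C14) | O=C1C[C@@H]2CC[C@@]3([C@@H]2O1)[C@H](CCCO[Si](c4ccccc4)(c4ccccc4)C(C)(C)C)/C(=C(\C)CO[Si](c4ccccc4)(c4ccccc4)C(C)(C)C)CC[C@]3(C)O | intermediate
30 | α-[bis(2,2,2-trifluoroethoxy)phosphoryl] γ-lactone, C15 epimers | O=C1C(P(=O)(OCC(F)(F)F)OCC(F)(F)F)[C@@H]2CC[C@@]3([C@@H]2O1)[C@H](CCCO[Si](c4ccccc4)(c4ccccc4)C(C)(C)C)/C(=C(\C)CO[Si](c4ccccc4)(c4ccccc4)C(C)(C)C)CC[C@]3(C)O | intermediate
31 | 6-methylhept-5-en-2-one | CC(=O)CCC=C(C)C | starting material
32 | 6-methylhepta-1,5-dien-2-yl trifluoromethanesulfonate | C=C(OS(=O)(=O)C(F)(F)F)CCC=C(C)C | intermediate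
33 | (2E)-1,1-diethoxy-8-methyl-4-methylidenenona-2,7-diene | CCOC(OCC)/C=C/C(=C)CCC=C(C)C | intermediate
34 | (2E)-8-methyl-4-methylidenenona-2,7-dienal | O=C/C=C/C(=C)CCC=C(C)C | intermediate
35 | (Z)-α-alkylidene γ-lactone (dienyl group cis to the lactone carbonyl) | O=C1/C(=C\C=C\C(=C)CCC=C(C)C)[C@@H]2CC[C@@]3([C@@H]2O1)[C@H](CCCO[Si](c4ccccc4)(c4ccccc4)C(C)(C)C)/C(=C(\C)CO[Si](c4ccccc4)(c4ccccc4)C(C)(C)C)CC[C@]3(C)O | intermediate
36 | triol: free C28, C26 and C10 hydroxyls, C1 and C3 as silyl ethers | OC/C(=C\C=C\C(=C)CCC=C(C)C)[C@@H]1CC[C@]2([C@H](CCCO[Si](c3ccccc3)(c3ccccc3)C(C)(C)C)/C(=C(\C)CO[Si](c3ccccc3)(c3ccccc3)C(C)(C)C)CC[C@]2(C)O)[C@@H]1O | intermediate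
37 | C28 acetate of 36 | CC(=O)OC/C(=C\C=C\C(=C)CCC=C(C)C)[C@@H]1CC[C@]2([C@H](CCCO[Si](c3ccccc3)(c3ccccc3)C(C)(C)C)/C(=C(\C)CO[Si](c3ccccc3)(c3ccccc3)C(C)(C)C)CC[C@]2(C)O)[C@@H]1O | intermediate
38 | desilylated acetate (C1 allylic alcohol, C3 alcohol) | CC(=O)OC/C(=C\C=C\C(=C)CCC=C(C)C)[C@@H]1CC[C@]2([C@H](CCCO)/C(=C(\C)CO)CC[C@]2(C)O)[C@@H]1O | intermediate
39 | CNP0204268.1 | CC(=O)OC/C(=C\C=C\C(=C)CCC=C(C)C)[C@@H]1CC[C@]2([C@H](CCCO)/C(=C(\C)C=O)CC[C@]2(C)O)[C@@H]1O | target

**Step count and risks**

Total step count: 28. Longest linear sequence: 26 steps (steps 1–21 and 24–28; steps 22–23 make the dienal).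

Steps most likely to fail:

Step 12 (Proposed new method). After the C6–C11 bond has formed, the tertiary centre at C10 may lose a proton or the allylic silyl ether may ionize before the enolate oxygen closes the bridge, and bond formation at C10 (five-membered ring) may compete. Fallback, from 17 back to 20: the closure is run as the known Lewis-acid ene-type cyclization of an enal onto an alkene (EtAlCl2, CH2Cl2, −78 °C, proton transfer from the C10 methyl to the enolate carbon), which should give the methylidene aldehyde F1. Pinnick oxidation (NaClO2, NaH2PO4, 2-methylbut-2-ene) gives the methylidene acid F2. Iodolactonization (I2, NaHCO3, MeCN, 0 °C) then makes the O–C10 bond under tether control, Markovnikov at the tertiary carbon and only for the isomer with the arm cis, to give the bridged iodolactone F3. Bu3SnH/AIBN (PhH, 80 °C) removes iodine to give the bridged lactone F4. DIBAL-H (1.1 equiv, CH2Cl2, −78 °C) should reduce the δ-lactone in preference to the hindered conjugated ester to the silyl lactol F5, and TBAF (THF) then gives 20, where the route continues with step 14.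

Step 19. Facial selectivity in the alkylation of the dianion may be poor, or the β-hydroxy ketone may open by retro-aldol cleavage before it is enolized. Fallback, from 26 back to 29: dehydrogenation with IBX (DMSO/PhMe, 70 °C) gives the spiro cyclopentenone F6. Me4NBH(OAc)3 (MeCN/AcOH, −20 °C) reduces the carbonyl 1,2 with delivery from the C10 hydroxyl and gives the cyclopentenol F7 with the C26 oxygen on the C6 face. Ethyl vinyl ether and N-bromosuccinimide (CH2Cl2, −40 °C) convert this hydroxyl into the bromoacetal F8. Bu3SnH/AIBN (PhH, 80 °C) closes the tetrahydrofuran by 5-exo-trig radical cyclization (Ueno–Stork), which can only deliver C15 to C14 on the face of the C26 oxygen, to give the cyclic ethoxy acetal F9. Jones oxidation (CrO3, H2SO4, acetone, 0 °C) turns the acetal into lactone 29, where the route continues with step 21.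

Step 24. Z-selectivity may erode in the olefination of the cyclic, α-branched phosphonate, and O- instead of C-phosphorylation in step 21 would feed the same problem. Fallback, from 27 back to 38: 27 is reduced as in step 20 but the diol is trapped before lactonization (Me4NBH(OAc)3, MeCN/AcOH, −20 °C; then TESOTf, 2,6-lutidine, CH2Cl2, −78 °C) as the bis-triethylsilyl ether methyl ester F10. LDA (2.2 equiv) and ClP(O)(OCH2CF3)2 (THF, −78 °C) give the open-chain phosphonoacetate F11. A classical acyclic Still–Gennari olefination with 34 (KHMDS, 18-crown-6, THF, −78 °C) should give the Z-enoate F12. DIBAL-H gives the allylic alcohol F13, Ac2O/pyridine gives the allylic acetate F14, and TBAF/AcOH (THF) removes the two triethylsilyl and the two tert-butyldiphenylsilyl groups to give 38, where the route continues with step 28.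

Further compounds

F1 | step 12 | methylidene aldehyde | CC(C)(C)[Si](C)(C)O[C@H]1CCC[C@]12[C@H](CC=O)/C(=C(\C)C(=O)OC)CCC2=C
F2 | step 12 | methylidene acid | CC(C)(C)[Si](C)(C)O[C@H]1CCC[C@]12[C@H](CC(=O)O)/C(=C(\C)C(=O)OC)CCC2=C
F3 | step 12 | bridged iodolactone | CC(C)(C)[Si](C)(C)O[C@H]1CCC[C@]12[C@@H]3CC(=O)O[C@@]2(CI)CC/C3=C(/C)C(=O)OC
F4 | step 12 | bridged lactone | CC(C)(C)[Si](C)(C)O[C@H]1CCC[C@]12[C@@H]3CC(=O)O[C@@]2(C)CC/C3=C(/C)C(=O)OC
F5 | step 12 | silyl lactol | CC(C)(C)[Si](C)(C)O[C@H]1CCC[C@]12[C@@H]3CC(O)O[C@@]2(C)CC/C3=C(/C)C(=O)OC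
F6 | step 19 | spiro cyclopentenone | O=C1C=CC[C@]12[C@H](CCCO[Si](c3ccccc3)(c3ccccc3)C(C)(C)C)/C(=C(\C)CO[Si](c3ccccc3)(c3ccccc3)C(C)(C)C)CC[C@]2(C)O
F7 | step 19 | cyclopentenol | O[C@@H]1C=CC[C@]12[C@H](CCCO[Si](c3ccccc3)(c3ccccc3)C(C)(C)C)/C(=C(\C)CO[Si](c3ccccc3)(c3ccccc3)C(C)(C)C)CC[C@]2(C)O
F8 | step 19 | bromoacetal | CCOC(CBr)O[C@@H]1C=CC[C@]12[C@H](CCCO[Si](c3ccccc3)(c3ccccc3)C(C)(C)C)/C(=C(\C)CO[Si](c3ccccc3)(c3ccccc3)C(C)(C)C)CC[C@]2(C)O
F9 | step 19 | cyclic ethoxy acetal | CCOC1C[C@@H]2CC[C@@]3([C@@H]2O1)[C@H](CCCO[Si](c4ccccc4)(c4ccccc4)C(C)(C)C)/C(=C(\C)CO[Si](c4ccccc4)(c4ccccc4)C(C)(C)C)CC[C@]3(C)O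
F10 | step 24 | bis-triethylsilyl ether methyl ester | CC[Si](CC)(CC)O[C@@H]1[C@H](CC(=O)OC)CC[C@]12[C@H](CCCO[Si](c3ccccc3)(c3ccccc3)C(C)(C)C)/C(=C(\C)CO[Si](c3ccccc3)(c3ccccc3)C(C)(C)C)CC[C@]2(C)O[Si](CC)(CC)CC
F11 | step 24 | open-chain phosphonoacetate | CC[Si](CC)(CC)O[C@@H]1[C@H](C(C(=O)OC)P(=O)(OCC(F)(F)F)OCC(F)(F)F)CC[C@]12[C@H](CCCO[Si](c3ccccc3)(c3ccccc3)C(C)(C)C)/C(=C(\C)CO[Si](c3ccccc3)(c3ccccc3)C(C)(C)C)CC[C@]2(C)O[Si](CC)(CC)CC
F12 | step 24 | Z-enoate | COC(=O)/C(=C\C=C\C(=C)CCC=C(C)C)[C@@H]1CC[C@]2([C@H](CCCO[Si](c3ccccc3)(c3ccccc3)C(C)(C)C)/C(=C(\C)CO[Si](c3ccccc3)(c3ccccc3)C(C)(C)C)CC[C@]2(C)O[Si](CC)(CC)CC)[C@@H]1O[Si](CC)(CC)CC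
F13 | step 24 | allylic alcohol | OC/C(=C\C=C\C(=C)CCC=C(C)C)[C@@H]1CC[C@]2([C@H](CCCO[Si](c3ccccc3)(c3ccccc3)C(C)(C)C)/C(=C(\C)CO[Si](c3ccccc3)(c3ccccc3)C(C)(C)C)CC[C@]2(C)O[Si](CC)(CC)CC)[C@@H]1O[Si](CC)(CC)CC
F14 | step 24 | allylic acetate | CC(=O)OC/C(=C\C=C\C(=C)CCC=C(C)C)[C@@H]1CC[C@]2([C@H](CCCO[Si](c3ccccc3)(c3ccccc3)C(C)(C)C)/C(=C(\C)CO[Si](c3ccccc3)(c3ccccc3)C(C)(C)C)CC[C@]2(C)O[Si](CC)(CC)CC)[C@@H]1O[Si](CC)(CC)CC
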